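Minutes are the unit of the opening of these flasks and hours that of their end, so we turn the constants into times at the charged amounts. The flasks differ in the charge of fresh partner, and we want the target at the end of the run.

all flasks: solid substrate 0.18 M; coupling partner 0.180 M; time 8.0 h

| run | fresh partner |
|---|---|
| Wednesday's | 0.00400 M |
| Thursday's | 0.0120 M |
| Tuesday's | 0.0400 M |
| Monday's | 0.100 M |
| Saturday's | 0.300 M |

1. amount of target at the end, in percent of the solid substrate charged for Wednesday's, Thursday's, Tuesday's, Monday's, Saturday's, in this order
2. the shape of the row from first to last (falls, then rises / rises, then falls / falls all the way / rises all the way / hardly changes)

- percent here means solid substrate units held: one homo product counts as two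
- what is said of target includes idle adduct
- where a step has two of a species, its rate is k times that concentration squared, and two are used at each turn
- solid substrate is a solid; its amount is given per volume of the solution
- at the start none of the solid substrate is in solution
- "hardly changes" means that all values lie within two and a half points (for a concentration: within two and a half percent of the largest)
- run time (Wednesday's): 8.0 h

    starting material + coupling partner → open intermediate (k1 = 0.0191 M⁻¹ min⁻¹)
    coupling partner + fresh partner → second intermediate (k2 = 0.528 M⁻¹ min⁻¹)
    open intermediate + second intermediate ⇌ target (K3 = 23.6 M⁻¹, k3 = 0.150 M⁻¹ min⁻¹)
    2 open intermediate → homo product (k4 = 0.0575 M⁻¹ min⁻¹)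
    coupling partner + target ⇌ idle adduct, settled at all times (K5 = 9.7 M⁻¹)
    solid substrate ⇌ starting material, rate k6*(cs6 - [starting material]) while solid is left; crystals form when [starting material] > cs6 (cs6 = 0.15 M, k6 = 0.239 min⁻¹)

In the first instants solid substrate goes into solution with a time constant of 4.18 min, and we take [starting material] as its solubility, 0.15 M, while solid is left. Coupling partner then has two takers: starting material, with constant 0.0191 M⁻¹ min⁻¹, and fresh partner, with constant 0.528 M⁻¹ min⁻¹. So we carry one quantity, the parity concentration: the [fresh partner] at which both takers draw coupling partner equally fast, namely the first constant times the solubility over the second constant, 0.00543 M. While [starting material] stands at that solubility, the [fresh partner] over parity is a selectivity factor: coupling partners going to fresh partner for each one going to starting material.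

In the middle, at charged coupling partner, fresh partner has a half-life of 7.29 min, against 3.36 h for starting material, so second intermediate comes first and open intermediate follows slowly. One target takes one of each, while open intermediate can also pair with itself to homo product.

Towards the end we see two ceilings. In Wednesday's flask target holds one fresh partner each, so its ceiling is 2.22% of the solid charged. In Saturday's flask fresh partner exceeds coupling partner, which makes coupling partner the limiting reagent. Summing the share while [fresh partner] falls to 0.120 M gives parity times the logarithm of that fall, so we reckon the open intermediate made there as 2.76% of the solid charged, and take this as that flask's ceiling. We commit to a row that rises, then falls, and reckon no further.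

The forecast gives values where we gave ceilings: 1.5%, 4.3%, 12%, 17%, 2%, shape rises, then falls. Of the last flask it says that “fresh partner quickly uses up all the coupling partner before the slow first step can make open intermediate”.

The simulation gives 1.31%, 3.82%, 11.1%, 16.3%, 1.51%, shape rises, then falls. The row turns at fresh partner 0.090 M, with Wednesday's charge below and Saturday's above; a run placing the turn outside that span would overturn the forecast's shape.

The consumption of coupling partner is the main reason for the drop in Saturday's flask: with it taken away, that flask ends at 67.2% of target, not 1.51%. Saturday's charge stands 55.3 times parity, and after 8.00 h coupling partner is at 0% and target at 1.51%, under our ceiling. Wednesday's charge stands 0.737 times parity, and after 8.00 h the starting material consumed in Wednesday's flask comes to 0.109 M, against 0.00400 M of fresh partner charged.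

Its constants belong to no real substance.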